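## Analysis of the target

The target is a 2,3-dihydro-1H-indene (indane). Its benzo ring A (C3a to C7a) carries hydroxyl groups at C4 and C6, and the five-membered ring carries a 4-hydroxybenzoyl group at C1, a 4-hydroxyphenyl group at C2 and a 3,5-dihydroxyphenyl group at C3. C1, C2 and C3 are contiguous stereocentres, all R, and the three substituents stand on the same face of the five-membered ring, so H-1, H-2 and H-3 are mutually cis; this is the most crowded diastereomer. The sensitive sites are the five free phenols (air oxidation), the C1–H bond, which is α to the ketone and benzylic and would epimerise to the less strained 1,2-trans isomer with acid or base, and C3, a benzylic carbon ortho and para to the oxygens of ring A that ionises under acid. The difficulty is to produce a contra-thermodynamic all-cis array on a congested ring in one absolute configuration, without a heteroatom stereocentre to relay from, and never to expose it afterwards to equilibrating conditions. The strategy rests on the substitution of the five-membered ring: C1 is bonded to C7a of ring A and to the carbonyl carbon, C2 to an aryl group and C3 to C3a. At the indene oxidation level C1 and C2 are therefore the two carbons of a diarylalkyne attached to C7a, C3 is a benzylic carbanion attached to C3a, and the carbonyl carbon can come from carbon monoxide. The atom labels C1 to C7a used below are those of the target indane, also for intermediates whose systematic names are numbered otherwise.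

## Retrosynthetic reasoning

**14 back to 13.** The five phenolic O–H bonds are traced back to benzyl ethers. Benzyl is the one common phenol protection that falls under neutral, non-ionising conditions; cleavage of other ethers by Lewis or Brønsted acids would put C1 and C3 at risk. The forward step only has to spare the aryl ketone.

**13 back to 12.** The C1–H and C2–H bonds are cut together, which leads to indene 12 with a C1=C2 double bond. Syn delivery of two hydrogens to the face of 12 opposite the C3 aryl group pushes the aroyl group and the C2 aryl group onto the face of that aryl group, so the all-cis relation is written in one kinetic event. The C3–H of 12 is doubly benzylic and vinylogously α to the ketone, so the enantiomers of 12 interconvert under a weak base, and a chiral hydrogenation catalyst can funnel racemic 12 into one enantiomer of 13. The forward reaction must reduce a tetrasubstituted alkene without touching the ketone or the benzyl ethers, with a base too weak to epimerise C1 of the product.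

**12 back to 10, through 11.** A carboxyl group is added to C3; in the forward direction the C3–carboxyl bond is broken by decarboxylation. The ester is what makes C3 a usable carbanion in the ring-forming step. As a tert-butyl ester it is removed by acid alone, and the free acid 11 is a vinylogous β-keto acid that decarboxylates to the conjugated indene. The quaternary C3 of 10 is racemic, which does not matter because the centre is levelled here.

**10 back to 7, 8 and 9.** Three bonds are cut: C2–C3, C1–C(O) and C(O)–aryl. The cut is made here because C1 carries both ring A and the acyl carbon. With C1 and C2 as an alkyne on C7a, a C3 nucleophile tethered at C3a can only reach C2 (five-membered ring), which leaves C1 as the metal-bearing carbon that takes the acyl group. An acyl group placed on the alkyne beforehand, as an ynone, would sit on the carbon that the nucleophile must attack and give the wrong regiochemistry. The acyl unit therefore has to arrive during the ring closure, assembled on palladium from iodide 8 and carbon monoxide 9. The gain is the complete carbon skeleton, the ring and the ketone in one operation from three simple components, with the C1=C2 double bond exactly where the endgame needs it. The forward reaction must make carbonyl insertion precede alkyne activation and must direct the carbanion to the alkyne and not to the acyl group.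

**7 back to 4 and 6.** The C3–C3a bond is cut to aryl bromide 4 and the enolate of arylacetate 6 (palladium-catalysed enolate arylation). C3a is ortho and para to the two oxygens of ring A, so a halogen can be put there by electrophilic substitution. The reverse pairing, an ester already on the alkynyl ring with 1 as the halide, would bring carbanion, alkyne and arylpalladium together and invite the carbonyl-free annulation; in the chosen pairing only the product carries both functions.

**6 back to 1 and 5; 4 back to 3; 3 back to 1 and 2.** Ester 6 comes from bromide 1 and tert-butyl acetate 5 by the same enolate arylation. Bromide 4 comes from alkyne 3 by ring bromination at C3a. Alkyne 3 comes from 1 and alkyne 2 by Sonogashira coupling, which forms the C7a–C1 bond; C7a is meta to both oxygens and must therefore come from the halide of 1. Bromide 1 thus supplies both resorcinol rings.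

## Alternatives that were turned down

Alternative 1: The bonds from C2 and C3 to their aryl groups are cut. This leads back to an indene that already has the aroyl group and a disposable benzyl ester on a quaternary C1 and an unsubstituted C2=C3 bond (A2).
- Forward key step: the arylpalladium formed from iodide 8 would add syn across C2=C3, aryl to C2 and palladium to the benzylic C3. The boronic acid A3 would then hand its aryl group to C3 with retention, giving the cis-2,3-diarylindane A1 as a pair of C1 epimers. One hydrogenolysis would remove the benzyl ester and all benzyl ethers, and the β-keto acid would lose its carboxyl group.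
- For it: the cis relation of the two aryl groups follows from the syn mechanism; β-hydride elimination is shut off because the only hydrogen on C2 ends anti to palladium; a chiral ligand could in principle set C2 and C3; the endgame is one step shorter.
- Against it: C2 is neopentyl next to the quaternary C1, and C3 sits beside the C4 benzyloxy group and must take a 3,5-disubstituted aryl group, so the coupling is crowded at both carbons. The racemic quaternary C1 of A2 shows a chiral catalyst two unlike faces, so matched and mismatched substrate enantiomers would erode selectivity at C2 and C3. C1 is finally set by protonation of the enol left by decarboxylation, a step with no controlling element in which the wanted all-cis isomer is the less stable one. A2 also needs its own multistep synthesis.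
- Comparison: this alternative is stronger in making the cis-2,3 relation directly by a known type of reaction and in its shorter endgame. The chosen strategy offers instead a single event that sets C1 together with C2 and C3 by delivery of hydrogen rather than by protonation, and an assembly of ring, skeleton and ketone from a four-step precursor.

Alternative 2: The C1–C7a bond is cut by viewing the indene as the ring-contracted product of the six-membered diazo ketone A5, in which the carbonyl carbon still lies between C7a and the diazo carbon (the later C1).
- Forward key step: on irradiation A5 would lose nitrogen, C7a would shift from the carbonyl carbon to the former diazo carbon (Wolff rearrangement), and a thiol would trap the ketene as the thioester A4. A thioester cross-coupling with an arylmetal would give the aryl ketone; the endgame would then be the one used here, since A4 has the same labile C3–H.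
- For it: photochemical Wolff contraction of diazonaphthalenones is among the most dependable ring contractions; it needs no metal and no gas under pressure and tolerates crowding.
- Against it: A5 is a fully substituted naphthalene derivative with both aryl groups and both ring oxygens in defined positions, so its synthesis is at least as demanding as that of the indene, and the six-membered ring is built only to be discarded. The aryl group of the ketone costs one more C–C coupling at a hindered, tetrasubstituted enoyl thioester. A5 contains a cis-stilbene chromophore that absorbs in the same region and can photocyclise.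
- Comparison: on precedent for the key step this alternative is clearly stronger. The chosen strategy offers step economy in its place: it forms the ring once, brings in the ketone with its aryl group in the same operation and starts from a precursor made in four steps.

Alternative 3: The two bonds from ring A to the five-membered ring, C1–C7a and C3–C3a, are cut. This leads to an aryne (released from the silyl triflate A8) and an open C1–C2–C3 chain, the β-keto ester A7 with a second ketone at C3.
- Forward key step: with a fluoride source the enolate carbon C1 of A7 would add to C7a of the aryne, the position meta to the C4 benzyloxy group. The aryl anion formed at C3a would add to the C3 ketone and close the ring to the 3-hydroxyindane A6. Removal of the tertiary hydroxyl group, cleavage of the allyl ester and decarboxylation would follow.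
- For it: no transition metal in the ring-forming step; regiochemistry fixed reliably by the polarisation of the alkoxy aryne; two ring bonds in one step; an ester that leaves under neutral conditions.
- Against it: in aryne reactions of β-keto esters the aryl anion normally attacks the neighbouring ketone and the four-membered intermediate fragments (acyl–alkyl insertion), so the aroyl ketone on C1 competes with the C3 ketone, and the acidic C2–H can quench the anion. A6 has C3 at the wrong oxidation level and none of its centres is of use: C3 must be deoxygenated by way of the C2=C3 alkene, C1 is again left to a protonation after decarboxylation, and the only handle for absolute configuration would be asymmetric hydrogenation of an unfunctionalised tetrasubstituted diarylalkene. A7 and A8 both need several steps.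
- Comparison: this alternative is stronger in regiocontrol and in avoiding pressure equipment. The chosen strategy delivers C1, C2 and C3 at the correct oxidation level straight away and leaves an enone with a labile C3–H as the handle for the asymmetric step.

Key step: step 5

Assumption: which antipode of the diphosphine leads to the (1R,2R,3R) series cannot be derived with confidence for this substrate; the ligand in step 7 is defined as the one that gives this series.

## Route

Step 1
Reactants: 1 1-bromo-3,5-bis(benzyloxy)benzene; 2 1-(benzyloxy)-4-ethynylbenzene
Product: 3 1,3-bis(benzyloxy)-5-{[4-(benzyloxy)phenyl]ethynyl}benzene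
Conditions: PdCl2(MeCN)2 (2 mol %), XPhos (6 mol %), Cs2CO3 (2.5 equiv), MeCN, 80 °C
Reagents that add atoms: none
Why: Copper-free Sonogashira coupling; the bulky biarylphosphine makes oxidative addition into the aryl bromide easy and the absence of copper avoids oxidative homocoupling of alkyne 2, while the benzyl ethers are inert.

Step 2
Reactants: 3 1,3-bis(benzyloxy)-5-{[4-(benzyloxy)phenyl]ethynyl}benzene
Product: 4 1,5-bis(benzyloxy)-2-bromo-3-{[4-(benzyloxy)phenyl]ethynyl}benzene
Conditions: NBS (1.0 equiv), MeCN/CH2Cl2, 0 °C, dark
Reagents that add atoms: N-bromosuccinimide, O=C1CCC(=O)N1Br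
Why: Electrophilic aromatic bromination; the resorcinol diether ring is by far the most nucleophilic site, and the position ortho to the alkyne and para to a benzyloxy group (the later C3a) is attacked in preference to the position flanked by two benzyloxy groups, as is usual for 3,5-dialkoxyaryl compounds. A diarylalkyne does not add NBS under anhydrous, acid-free conditions, and one equivalent at 0 °C limits dibromination.

Step 3
Reactants: 1 1-bromo-3,5-bis(benzyloxy)benzene; 5 tert-butyl acetate
Product: 6 tert-butyl 2-[3,5-bis(benzyloxy)phenyl]acetate
Conditions: 5 (1.5 equiv), LiN(SiMe3)2 (2.5 equiv), Pd(dba)2 (2 mol %), P(t-Bu)3 (2 mol %), toluene, rt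
Reagents that add atoms: none
Why: Palladium-catalysed α-arylation of an ester enolate; the lithium enolate of 5 couples with the unhindered bromide 1 through a monoligated arylpalladium bromide, and the tert-butyl group suppresses Claisen condensation.

Step 4
Reactants: 4 1,5-bis(benzyloxy)-2-bromo-3-{[4-(benzyloxy)phenyl]ethynyl}benzene; 6 tert-butyl 2-[3,5-bis(benzyloxy)phenyl]acetate
Product: 7 tert-butyl 2-[2,4-bis(benzyloxy)-6-{[4-(benzyloxy)phenyl]ethynyl}phenyl]-2-[3,5-bis(benzyloxy)phenyl]acetate (racemic)
Conditions: 6 (1.2 equiv), LiN(SiMe3)2 (2.3 equiv), toluene, 0 °C; then 4, Pd(dba)2 (5 mol %), P(t-Bu)3 (5 mol %), 25 to 50 °C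
Reagents that add atoms: none
Why: Palladium-catalysed α-arylation of an ester enolate, here forming the C3–C3a bond; the monoligated P(t-Bu)3 catalyst tolerates the two ortho substituents of 4. In toluene the product is held as an aggregated lithium enolate, a poor nucleophile towards its own alkyne, and the excess enolate of 6 consumes the arylpalladium bromide before it can activate that triple bond. The new stereocentre forms as a racemate and is levelled in step 6.

Step 5
Reactants: 7 tert-butyl 2-[2,4-bis(benzyloxy)-6-{[4-(benzyloxy)phenyl]ethynyl}phenyl]-2-[3,5-bis(benzyloxy)phenyl]acetate; 8 1-(benzyloxy)-4-iodobenzene; 9 carbon monoxide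
Product: 10 tert-butyl 5,7-bis(benzyloxy)-1-[3,5-bis(benzyloxy)phenyl]-3-[4-(benzyloxy)benzoyl]-2-[4-(benzyloxy)phenyl]-1H-indene-1-carboxylate (racemic)
Conditions: 8 (1.5 equiv), CO (5 bar), Pd2(dba)3 (5 mol %), PPh3 (20 mol %), Cs2CO3 (2.0 equiv), DMSO, 60 °C
Reagents that add atoms: none
Why: Proposed new method: zerovalent palladium inserts into the C–I bond of 8, and CO insertion, fast for an electron-rich aryl group under pressure, gives a divalent aroylpalladium iodide that is the resting electrophile and binds the C1–C2 triple bond of 7. Cs2CO3 in DMSO maintains a low concentration of the ester-stabilised C3 carbanion, which adds to C2 on the side away from palladium and closes the five-membered ring in a 5-endo-dig mode; the 4-exo closure at C1 would give a benzocyclobutene and is not accessible. The vinyl(aroyl)palladium at C1 then reductively eliminates, forming C1–C(O) and returning zerovalent palladium. The closest known reaction types are the palladium-catalysed carboannulation of 2-(2-alkynylphenyl)malonates with aryl halides to indenes and the carbonylative cyclisation of 2-alkynylanilides with aryl iodides and CO to 3-aroylindoles; the proposal joins the carbon nucleophile of the first to the acyl electrophile of the second. Three selectivities are needed: CO insertion before alkyne activation (secured by CO pressure and moderate temperature, otherwise the aryl group is transferred to C1), attack at C2 (secured by the tether), and attack of the carbanion on the alkyne and not on the acyl carbon (the tertiary diarylacetate carbanion is too hindered for acyl transfer to a quaternary centre). No stereocentre of the target is set, since the quaternary carbon of 10 is racemic and is levelled by the decarboxylation of step 6.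

Step 6
Reactants: 10 tert-butyl 5,7-bis(benzyloxy)-1-[3,5-bis(benzyloxy)phenyl]-3-[4-(benzyloxy)benzoyl]-2-[4-(benzyloxy)phenyl]-1H-indene-1-carboxylate
Product: 12 {5,7-bis(benzyloxy)-1-[3,5-bis(benzyloxy)phenyl]-2-[4-(benzyloxy)phenyl]-1H-inden-3-yl}[4-(benzyloxy)phenyl]methanone (racemic), via indene-1-carboxylic acid 11 (not isolated)
Conditions: TFA/CH2Cl2 (1:4), 0 °C to rt; evaporate; then Et3N (0.2 equiv), toluene, 50 °C
Reagents that add atoms: none
Why: Acidolysis of the tert-butyl ester by the E1 pathway is indifferent to the congestion at C3, and acid 11 is a vinylogous β-keto acid whose carboxylate loses CO2 to an aroyl-stabilised indenide on gentle warming with a trace of amine. Reprotonation under these equilibrating conditions should favour 12, the tautomer in which C1=C2 is conjugated with the ketone and the C3 aryl group is turned out of the plane of the C4 benzyloxy group; short exposure to dilute acid at low temperature spares the benzyl ethers.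

Step 7
Reactants: 12 {5,7-bis(benzyloxy)-1-[3,5-bis(benzyloxy)phenyl]-2-[4-(benzyloxy)phenyl]-1H-inden-3-yl}[4-(benzyloxy)phenyl]methanone
Product: 13 [(1R,2R,3R)-4,6-bis(benzyloxy)-3-[3,5-bis(benzyloxy)phenyl]-2-[4-(benzyloxy)phenyl]-2,3-dihydro-1H-inden-1-yl][4-(benzyloxy)phenyl]methanone (all-cis)
Conditions: H2 (80 bar), Ru(OAc)2(H8-BINAP) (5 mol %; ligand enantiomer chosen to give 13), Et3N (0.5 equiv), CH2Cl2/MeOH (3:1), 40 °C
Reagents that add atoms: none
Why: Proposed new method: the C3–H of 12 is doubly benzylic and vinylogously α to the ketone, so Et3N interconverts the enantiomers through the indenide, while the C1–H of the product, several pK units less acidic, stays untouched. The chiral ruthenium hydride, anchored by the ketone oxygen, reduces the enantiomer whose open face (anti to the C3 aryl group) matches its own preference and delivers both hydrogens to C1 and C2 from that face, which sets the all-cis (1R,2R,3R) array in one event: C3 by catalyst selection in the dynamic kinetic resolution, C1 and C2 by syn addition anti to the C3 aryl group. The closest known reaction types are the ruthenium- and rhodium-catalysed asymmetric hydrogenation of tetrasubstituted cyclic enones to cis products and the dynamic kinetic resolution of γ-epimerisable cyclic enones in copper hydride conjugate reduction; the homogeneous catalyst leaves the aryl ketone and the benzyl ethers alone.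

Step 8
Reactants: 13 [(1R,2R,3R)-4,6-bis(benzyloxy)-3-[3,5-bis(benzyloxy)phenyl]-2-[4-(benzyloxy)phenyl]-2,3-dihydro-1H-inden-1-yl][4-(benzyloxy)phenyl]methanone
Product: 14 [(1R,2R,3R)-3-(3,5-dihydroxyphenyl)-4,6-dihydroxy-2-(4-hydroxyphenyl)-2,3-dihydro-1H-inden-1-yl](4-hydroxyphenyl)methanone (all-cis)
Conditions: H2 (1 atm), Pd/C (10 wt %), EtOAc/EtOH (1:1), rt; filtration, evaporation below 30 °C, reversed-phase chromatography with neutral eluent
Reagents that add atoms: none
Why: Hydrogenolysis of the five benzyl ethers on palladium under neutral conditions at room temperature; without acid or base neither the C1–H α to the ketone nor the acid-labile benzylic C3 can epimerise. The electron-rich, hindered aryl ketone is reduced much more slowly than the O-benzyl groups are cleaved, so the reaction is stopped once the uptake for five benzyl groups is reached.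

## Compound list

1 | 1-bromo-3,5-bis(benzyloxy)benzene | Brc1cc(OCc2ccccc2)cc(OCc2ccccc2)c1 | starting material
2 | 1-(benzyloxy)-4-ethynylbenzene | C#Cc1ccc(OCc2ccccc2)cc1 | starting material
3 | 1,3-bis(benzyloxy)-5-{[4-(benzyloxy)phenyl]ethynyl}benzene | C(#Cc1ccc(OCc2ccccc2)cc1)c1cc(OCc2ccccc2)cc(OCc2ccccc2)c1 | intermediate
4 | 1,5-bis(benzyloxy)-2-bromo-3-{[4-(benzyloxy)phenyl]ethynyl}benzene | Brc1c(OCc2ccccc2)cc(OCc2ccccc2)cc1C#Cc1ccc(OCc2ccccc2)cc1 | intermediate
5 | tert-butyl acetate | CC(=O)OC(C)(C)C | starting material
6 | tert-butyl 2-[3,5-bis(benzyloxy)phenyl]acetate | CC(C)(C)OC(=O)Cc1cc(OCc2ccccc2)cc(OCc2ccccc2)c1 | intermediate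
7 | tert-butyl 2-[2,4-bis(benzyloxy)-6-{[4-(benzyloxy)phenyl]ethynyl}phenyl]-2-[3,5-bis(benzyloxy)phenyl]acetate, racemic | CC(C)(C)OC(=O)C(c1cc(OCc2ccccc2)cc(OCc2ccccc2)c1)c1c(OCc2ccccc2)cc(OCc2ccccc2)cc1C#Cc1ccc(OCc2ccccc2)cc1 | intermediate
8 | 1-(benzyloxy)-4-iodobenzene | Ic1ccc(OCc2ccccc2)cc1 | starting material
9 | carbon monoxide | [C-]#[O+] | starting material
10 | tert-butyl 5,7-bis(benzyloxy)-1-[3,5-bis(benzyloxy)phenyl]-3-[4-(benzyloxy)benzoyl]-2-[4-(benzyloxy)phenyl]-1H-indene-1-carboxylate, racemic | CC(C)(C)OC(=O)C1(c2cc(OCc3ccccc3)cc(OCc3ccccc3)c2)C(c2ccc(OCc3ccccc3)cc2)=C(C(=O)c2ccc(OCc3ccccc3)cc2)c2cc(OCc3ccccc3)cc(OCc3ccccc3)c21 | intermediate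
11 | 5,7-bis(benzyloxy)-1-[3,5-bis(benzyloxy)phenyl]-3-[4-(benzyloxy)benzoyl]-2-[4-(benzyloxy)phenyl]-1H-indene-1-carboxylic acid, racemic, not isolated | OC(=O)C1(c2cc(OCc3ccccc3)cc(OCc3ccccc3)c2)C(c2ccc(OCc3ccccc3)cc2)=C(C(=O)c2ccc(OCc3ccccc3)cc2)c2cc(OCc3ccccc3)cc(OCc3ccccc3)c21 | intermediate
12 | {5,7-bis(benzyloxy)-1-[3,5-bis(benzyloxy)phenyl]-2-[4-(benzyloxy)phenyl]-1H-inden-3-yl}[4-(benzyloxy)phenyl]methanone, racemic | O=C(c1ccc(OCc2ccccc2)cc1)C1=C(c2ccc(OCc3ccccc3)cc2)C(c2cc(OCc3ccccc3)cc(OCc3ccccc3)c2)c2c(OCc3ccccc3)cc(OCc3ccccc3)cc21 | intermediate
13 | [(1R,2R,3R)-4,6-bis(benzyloxy)-3-[3,5-bis(benzyloxy)phenyl]-2-[4-(benzyloxy)phenyl]-2,3-dihydro-1H-inden-1-yl][4-(benzyloxy)phenyl]methanone, all-cis | O=C(c1ccc(OCc2ccccc2)cc1)[C@H]1c2cc(OCc3ccccc3)cc(OCc3ccccc3)c2[C@@H](c2cc(OCc3ccccc3)cc(OCc3ccccc3)c2)[C@H]1c1ccc(OCc2ccccc2)cc1 | intermediate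
14 | [(1R,2R,3R)-3-(3,5-dihydroxyphenyl)-4,6-dihydroxy-2-(4-hydroxyphenyl)-2,3-dihydro-1H-inden-1-yl](4-hydroxyphenyl)methanone, all-cis | O=C(c1ccc(O)cc1)[C@H]1c2cc(O)cc(O)c2[C@@H](c2cc(O)cc(O)c2)[C@H]1c1ccc(O)cc1 | target

## Step count and least certain steps

Total: 8 steps. Longest linear sequence: 7 steps (steps 1, 2, 4, 5, 6, 7, 8); step 3 is the one-step side branch to 6.

**Step 5 (key step, proposed new method).** The most likely failure is loss of the order of events. If alkyne activation by arylpalladium outruns carbonyl insertion at the temperature needed to generate the carbanion, the aryl group and not the aroyl group is transferred to C1. If ring closure is slow because the carbanion concentration is low, the aroylpalladium is intercepted by carbonate or traces of water, or base-induced cyclisation with protonation at C1 takes over. The fallback uses known chemistry, sets out from 7 and comes back at 10, and separates ring closure from acylation. Deprotonation of 7 with KN(SiMe3)2 in THF at −78 °C and addition of iodine should effect the iodonium-triggered 5-endo-dig carbocyclisation to tert-butyl 5,7-bis(benzyloxy)-1-[3,5-bis(benzyloxy)phenyl]-2-[4-(benzyloxy)phenyl]-3-iodo-1H-indene-1-carboxylate F1. Carbonylative Suzuki–Miyaura coupling of F1 with 4-(benzyloxy)phenylboronic acid under 9 (Pd(PPh3)4, K2CO3, anisole, 80 °C) should then give 10.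

**Step 7 (proposed new method).** The most likely failures are absence of turnover (the tetrasubstituted, triaryl-flanked alkene is very hindered, and the indenide may bind ruthenium), weak discrimination between the enantiomers of 12 or its tautomer, and slow base-mediated epimerisation of the product at C1 towards the 1,2-trans isomer. The fallback gives up catalytic asymmetric induction for resolution; it sets out from 12 and comes back at 14, passing over 13. Hydrogenation of 12 over Pd/C (H2 1 atm, EtOAc/EtOH, rt) should add hydrogen syn from the face opposite the C3 aryl group and cleave the benzyl ethers in the same operation, giving the racemate of the all-cis target F2. The enantiomers would be separated by preparative HPLC on a chiral stationary phase (amylose tris(3,5-dimethylphenylcarbamate)) to give 14.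

**Step 4.** The most likely failures are sluggish coupling of the di-ortho-substituted bromide 4 with a secondary benzylic enolate, leading to hydrodebromination, and premature palladium-mediated cyclisation of the product enolate onto its own alkyne. The fallback forms the C3–C3a bond by carbonyl addition; it sets out from 4 (with 1) and comes back at 7. Bromide 1 is lithiated (n-BuLi, THF, −78 °C) and added to excess di-tert-butyl oxalate to give tert-butyl 2-[3,5-bis(benzyloxy)phenyl]-2-oxoacetate F3. Bromide 4 is lithiated in the same way and added to F3 to give tert-butyl 2-[2,4-bis(benzyloxy)-6-{[4-(benzyloxy)phenyl]ethynyl}phenyl]-2-[3,5-bis(benzyloxy)phenyl]-2-hydroxyacetate F4. The α-hydroxyl group is removed reductively with SmI2 (THF/HMPA, pivalic acid, rt), which gives 7.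

**Step 8.** The most likely failures are over-reduction of the aryl ketone on palladium (to the carbinol and on to the methylene compound) once the phenols are free, and epimerisation at C1 during isolation. The fallback replaces reductive cleavage by Lewis-acid dealkylation; it sets out from 13 and comes back at 14, and no new compound is made on the way (F0). BCl3 with pentamethylbenzene as a non-basic benzyl cation scavenger in CH2Cl2 at −78 °C, followed by a cold methanol quench, should remove the five benzyl groups without any reducing agent and below the temperature at which C1 or C3 equilibrate.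

## Further compounds

F1 | step 5 | tert-butyl 5,7-bis(benzyloxy)-1-[3,5-bis(benzyloxy)phenyl]-2-[4-(benzyloxy)phenyl]-3-iodo-1H-indene-1-carboxylate, racemic | CC(C)(C)OC(=O)C1(c2cc(OCc3ccccc3)cc(OCc3ccccc3)c2)C(c2ccc(OCc3ccccc3)cc2)=C(I)c2cc(OCc3ccccc3)cc(OCc3ccccc3)c21
F2 | step 7 | racemate of the all-cis target, (1R,2R,3R) and (1S,2S,3S) enantiomers | O=C(c1ccc(O)cc1)[C@H]1c2cc(O)cc(O)c2[C@@H](c2cc(O)cc(O)c2)[C@H]1c1ccc(O)cc1.O=C(c1ccc(O)cc1)[C@@H]1c2cc(O)cc(O)c2[C@H](c2cc(O)cc(O)c2)[C@@H]1c1ccc(O)cc1
F3 | step 4 | tert-butyl 2-[3,5-bis(benzyloxy)phenyl]-2-oxoacetate | CC(C)(C)OC(=O)C(=O)c1cc(OCc2ccccc2)cc(OCc2ccccc2)c1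
F4 | step 4 | tert-butyl 2-[2,4-bis(benzyloxy)-6-{[4-(benzyloxy)phenyl]ethynyl}phenyl]-2-[3,5-bis(benzyloxy)phenyl]-2-hydroxyacetate, racemic | CC(C)(C)OC(=O)C(O)(c1cc(OCc2ccccc2)cc(OCc2ccccc2)c1)c1c(OCc2ccccc2)cc(OCc2ccccc2)cc1C#Cc1ccc(OCc2ccccc2)cc1
F0 | step 8 | none | none
A1 | alternative 1 | benzyl (2S,3R)-4,6-bis(benzyloxy)-1-[4-(benzyloxy)benzoyl]-3-[3,5-bis(benzyloxy)phenyl]-2-[4-(benzyloxy)phenyl]-2,3-dihydro-1H-indene-1-carboxylate, 2,3-cis, both C1 epimers | O=C(OCc3ccccc3)C1(C(=O)c2ccc(OCc3ccccc3)cc2)c2cc(OCc3ccccc3)cc(OCc3ccccc3)c2[C@@H](c2cc(OCc3ccccc3)cc(OCc3ccccc3)c2)[C@H]1c1ccc(OCc2ccccc2)cc1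
A2 | alternative 1 | benzyl 4,6-bis(benzyloxy)-1-[4-(benzyloxy)benzoyl]-1H-indene-1-carboxylate, racemic | O=C(OCc3ccccc3)C1(C(=O)c2ccc(OCc3ccccc3)cc2)C=Cc2c(OCc3ccccc3)cc(OCc3ccccc3)cc21
A3 | alternative 1 | 3,5-bis(benzyloxy)phenylboronic acid | OB(O)c1cc(OCc2ccccc2)cc(OCc2ccccc2)c1
A4 | alternative 2 | S-ethyl 5,7-bis(benzyloxy)-1-[3,5-bis(benzyloxy)phenyl]-2-[4-(benzyloxy)phenyl]-1H-indene-3-carbothioate, racemic | CCSC(=O)C1=C(c2ccc(OCc3ccccc3)cc2)C(c2cc(OCc3ccccc3)cc(OCc3ccccc3)c2)c2c(OCc3ccccc3)cc(OCc3ccccc3)cc21
A5 | alternative 2 | 5,7-bis(benzyloxy)-4-[3,5-bis(benzyloxy)phenyl]-3-[4-(benzyloxy)phenyl]-2-diazonaphthalen-1(2H)-one | O=C1C(=[N+]=[N-])C(c2ccc(OCc3ccccc3)cc2)=C(c2cc(OCc3ccccc3)cc(OCc3ccccc3)c2)c2c(OCc3ccccc3)cc(OCc3ccccc3)cc21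
A6 | alternative 3 | allyl 4,6-bis(benzyloxy)-1-[4-(benzyloxy)benzoyl]-3-[3,5-bis(benzyloxy)phenyl]-3-hydroxy-2-[4-(benzyloxy)phenyl]-2,3-dihydro-1H-indene-1-carboxylate, racemic diastereomers | C=CCOC(=O)C1(C(=O)c2ccc(OCc3ccccc3)cc2)c2cc(OCc3ccccc3)cc(OCc3ccccc3)c2C(O)(c2cc(OCc3ccccc3)cc(OCc3ccccc3)c2)C1c1ccc(OCc2ccccc2)cc1
A7 | alternative 3 | allyl 2-[4-(benzyloxy)benzoyl]-3-[4-(benzyloxy)phenyl]-4-[3,5-bis(benzyloxy)phenyl]-4-oxobutanoate, racemic diastereomers | C=CCOC(=O)C(C(=O)c1ccc(OCc2ccccc2)cc1)C(c1ccc(OCc2ccccc2)cc1)C(=O)c1cc(OCc2ccccc2)cc(OCc2ccccc2)c1
A8 | alternative 3 | 3,5-bis(benzyloxy)-2-(trimethylsilyl)phenyl trifluoromethanesulfonate | C[Si](C)(C)c1c(OCc2ccccc2)cc(OCc2ccccc2)cc1OS(=O)(=O)C(F)(F)F
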